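**Retrosynthetic overview**

1. Dicitrinone I (15) ⇒ C2-symmetric methylene-bridged bis(decarboxycitrinin) 14, by 1,6-hydride reduction of one of its two identical quinone methides (C1=C8a → C1H2).
2. 14 ⇒ 2 × decarboxycitrinin 13 + CH2O (C7–CH2–C7' bonds, Knoevenagel–Michael).
3. 13 ⇒ triol 10 + HC(OEt)3 (C1–C8a and C1–O bonds: ring formylation next to the side chain, hemiacetal closure, loss of ROH to the quinone methide).
4. 10 ⇒ (2S,3S)-alcohol 7 (carbinol inversion, O-demethylation) ⇒ aryl Grignard reagent 6 + (2S,3S)-2,3-dimethyloxirane 5.
5. Ring order: the arene is bought; both pyran rings close in the same operation (step 6) as quinone methides; one of them becomes the isochroman in step 7.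

Assumption: the biosynthesis is taken to be citrinin-like (pyran from an ortho-formyl resorcinol and the side-chain carbinol, dehydrated to the quinone methide; isochroman half by reduction of such a quinone methide; the halves joined at C7 by a one-carbon unit at the formaldehyde level), and quinone methides are drawn as the 6-hydroxy-8-oxo tautomer of the target SMILES.

**Step 1**
Reactants: 1 1-bromo-3,5-dimethoxybenzene; 2 N,N-dimethylformamide
Product: 3 2-bromo-4,6-dimethoxybenzaldehyde
Conditions: POCl3 (1.3 equiv), DMF, 0 → 90 °C; then H2O, 60 °C
Reagents that add atoms: N,N-dimethylformamide (2), CN(C)C=O; water, O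
Why: Vilsmeier–Haack formylation goes para to one methoxy and ortho to the other (the carbon that will carry the ring methyl), the position between the two methoxy groups being less reactive toward the bulky chloroiminium ion; no stereocentre is formed.

**Step 2**
Reactants: 3 2-bromo-4,6-dimethoxybenzaldehyde
Product: 4 1-bromo-3,5-dimethoxy-2-methylbenzene
Conditions: Et3SiH (2.5 equiv), TFA, CH2Cl2, 0 °C → rt
Reagents that add atoms: none
Why: Ionic hydrogenation of an electron-rich aryl aldehyde passes through the stabilised 2,4-dimethoxybenzyl cation to the methyl group and leaves the C–Br bond alone; no stereocentre is formed.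

**Step 3**
Reactants: 4 1-bromo-3,5-dimethoxy-2-methylbenzene; 5 (2S,3S)-2,3-dimethyloxirane
Product: 7 (2S,3S)-3-(3,5-dimethoxy-2-methylphenyl)butan-2-ol, via aryl Grignard reagent 6 (not isolated)
Conditions: Mg, THF, reflux; then CuI (10 mol %), 5 (1.5 equiv), THF, −30 °C → rt; then 1 M aq. HCl, 0 °C
Reagents that add atoms: magnesium, [Mg] (held only by 6; absent from 7)
Why: Copper-catalysed SN2 opening of the C2-symmetric trans-epoxide by the aryl Grignard reagent (regiochemistry is degenerate) inverts the attacked carbon, which sets the benzylic centre as S (the final C4) from the enantiopure epoxide, while the untouched epoxide carbon becomes the (S)-carbinol.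

**Step 4**
Reactants: 7 (2S,3S)-3-(3,5-dimethoxy-2-methylphenyl)butan-2-ol; 8 formic acid
Product: 9 (2R,3S)-3-(3,5-dimethoxy-2-methylphenyl)butan-2-yl formate
Conditions: HCO2H (3 equiv), PPh3 (2 equiv), DIAD (2 equiv), THF, 0 °C → rt
Reagents that add atoms: formic acid (8), OC=O
Why: Mitsunobu esterification displaces the alkoxyphosphonium ion by formate in an SN2 step and so inverts the carbinol centre from S to R, giving the (2R,3S) relationship needed for the trans-3,4-dimethylpyran; the aryl group is a poor neighbouring group because both methoxy groups are meta to its ipso carbon.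

**Step 5**
Reactants: 9 (2R,3S)-3-(3,5-dimethoxy-2-methylphenyl)butan-2-yl formate
Product: 10 (2R,3S)-3-(3,5-dihydroxy-2-methylphenyl)butan-2-ol
Conditions: BBr3 (4 equiv), CH2Cl2, −78 → 0 °C; then MeOH, 0 °C → rt
Reagents that add atoms: none
Why: BBr3 cleaves both aryl methyl ethers by Lewis acid-assisted SN2 demethylation at low temperature, and the methanol quench (HBr/MeOH) transesterifies the formate and the aryl borates, so the triol is released with both stereocentres untouched.

**Step 6**
Reactants: 10 (2R,3S)-3-(3,5-dihydroxy-2-methylphenyl)butan-2-ol (2 equiv); 11 triethyl orthoformate; 12 formaldehyde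
Product: 14 7,7'-methanediylbis[(3R,4S)-6-hydroxy-3,4,5-trimethyl-3,4-dihydro-8H-isochromen-8-one], via decarboxycitrinin 13 (not isolated)
Conditions: HC(OEt)3 (1.1 equiv), TFA, CH2Cl2, 0 °C → rt; concentrate; then 37% aq. CH2O (0.5 equiv), NaOAc (10 mol %), EtOH, 40 °C
Reagents that add atoms: triethyl orthoformate (11), CCOC(OCC)OCC; formaldehyde (12), C=O
Why: Transorthoesterification at the side-chain hydroxyl followed by acid-promoted intramolecular Friedel–Crafts attack of the tethered alkoxycarbenium ion at the one ring position it can reach (para to one hydroxyl, ortho to the other) delivers the 1-ethoxy lactol ether, the masked ortho-formyl hemiacetal of citrinin biosynthesis, which loses ethanol to quinone methide 13 (the classical orthoformate closure of citrinin syntheses), after which formaldehyde condenses at C7, the single nucleophilic carbon of this vinylogous acid, and the 7-methylene intermediate is trapped by a second molecule of 13 in a Knoevenagel–Michael sequence of the dicoumarol type, no stereocentre being formed or touched.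

**Step 7**
Reactants: 14 7,7'-methanediylbis[(3R,4S)-6-hydroxy-3,4,5-trimethyl-3,4-dihydro-8H-isochromen-8-one]
Product: 15 dicitrinone I
Conditions: Et3N (1.0 equiv), NaBH4 (0.3 equiv), THF–EtOH (1:1), −40 → 0 °C; then AcOH
Reagents that add atoms: none
Why: Proposed new method: charge-gated desymmetrising 1,6-hydride reduction, in which one equivalent of Et3N turns the bis(vinylogous acid) 14 into its hydrogen-bonded mono-anion (first and second acidities expected to be well apart, as in dicoumarol), BH4− adds at C1 of the un-ionised quinone methide half with aromatisation as driving force (closest known reaction: hydride reduction of citrinin-type quinone methides to isochromans), and the proton of the remaining enol is then taken up by the new phenoxide so that the surviving quinone methide sits as an enolate that, like a 1,3-diketonate, resists borohydride and stops the reaction after one hydride per molecule; the two halves of 14 are homotopic and C1 becomes CH2, so no stereocentre is created or disturbed.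

**Compound list**

1 | 1-bromo-3,5-dimethoxybenzene | COc1cc(Br)cc(OC)c1 | starting material
2 | N,N-dimethylformamide | CN(C)C=O | starting material
3 | 2-bromo-4,6-dimethoxybenzaldehyde | COc1cc(Br)c(C=O)c(OC)c1 | intermediate
4 | 1-bromo-3,5-dimethoxy-2-methylbenzene | COc1cc(Br)c(C)c(OC)c1 | intermediate
5 | (2S,3S)-2,3-dimethyloxirane | C[C@@H]1O[C@H]1C | starting material
6 | (3,5-dimethoxy-2-methylphenyl)magnesium bromide | COc1cc(OC)c(C)c([Mg]Br)c1 | intermediate (not isolated)
7 | (2S,3S)-3-(3,5-dimethoxy-2-methylphenyl)butan-2-ol | C[C@H](O)[C@@H](C)c1cc(OC)cc(OC)c1C | intermediate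
8 | formic acid | OC=O | starting material
9 | (2R,3S)-3-(3,5-dimethoxy-2-methylphenyl)butan-2-yl formate | C[C@@H](OC=O)[C@@H](C)c1cc(OC)cc(OC)c1C | intermediate
10 | (2R,3S)-3-(3,5-dihydroxy-2-methylphenyl)butan-2-ol | C[C@@H](O)[C@@H](C)c1cc(O)cc(O)c1C | intermediate
11 | triethyl orthoformate | CCOC(OCC)OCC | starting material
12 | formaldehyde (37% aqueous solution) | C=O | starting material
13 | decarboxycitrinin, (3R,4S)-6-hydroxy-3,4,5-trimethyl-3,4-dihydro-8H-isochromen-8-one | CC1=C2C(=CO[C@H](C)[C@H]2C)C(=O)C=C1O | intermediate (not isolated)
14 | 7,7'-methanediylbis[(3R,4S)-6-hydroxy-3,4,5-trimethyl-3,4-dihydro-8H-isochromen-8-one] (methylene-bridged bis(decarboxycitrinin)) | CC1=C2C(=CO[C@H](C)[C@H]2C)C(=O)C(CC2=C(O)C(C)=C3C(=CO[C@H](C)[C@H]3C)C2=O)=C1O | intermediate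
15 | dicitrinone I, (3R,4S)-7-{[(3R,4S)-6,8-dihydroxy-3,4,5-trimethyl-3,4-dihydro-1H-isochromen-7-yl]methyl}-6-hydroxy-3,4,5-trimethyl-3,4-dihydro-8H-isochromen-8-one | CC1=C2C(=CO[C@H](C)[C@H]2C)C(=O)C(Cc2c(O)c(C)c3c(c2O)CO[C@H](C)[C@H]3C)=C1O | target

**Totals and risks**

Total step count: 7. Longest linear sequence: 7 steps (1 → 15; the route is linear because both halves of the target come from the same triol 10).

The three steps most likely to fail:

- **Step 7.** The hydride may fail to discriminate, giving the doubly reduced bis-isochroman beside unreacted 14. The fallback gives up the desymmetrisation and joins two different monomers by a directed ortho-quinone methide coupling. It sets out from 13, which is isolated after the orthoformate stage of step 6 instead of being treated with formaldehyde. Half of 13 is reduced (NaBH4, EtOH, 0 °C) to decarboxydihydrocitrinin F1. F1, whose only free ring position is C7, is aminomethylated with dimethylmethyleneiminium iodide (CH2=NMe2+ I−, CH2Cl2, rt) to the Mannich base (3R,4S)-7-[(dimethylamino)methyl]-3,4,5-trimethyl-3,4-dihydro-1H-isochromene-6,8-diol F2. F2 and the other half of 13 are heated together (1,4-dioxane, 90 °C); F2 loses dimethylamine to the 7-methylidene ortho-quinone methide F3, which 13 captures by Michael addition at C7. This gives 15 directly, so the fallback comes back to the route at 15 and bypasses 14.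

- **Step 6.** Formylation between the two hydroxyls or a second formylation of 13 may compete with the tethered closure, and 13 may suffer in the aqueous second stage. The fallback blocks the position between the hydroxyls with the carboxyl group that citrinin itself carries. It sets out from 10. Kolbe–Schmitt carboxylation (KHCO3, CO2, glycerol, 150 °C) gives 2,6-dihydroxy-4-[(2S,3R)-3-hydroxybutan-2-yl]-3-methylbenzoic acid F4. HC(OEt)3 followed by dilute HCl closes the pyran to citrinin F5. Heating (DMF, 120 °C) decarboxylates this vinylogous beta-keto acid to 13, where the fallback comes back to the route; 13 is then isolated and bridged with CH2O as in the second stage of step 6 to give 14.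

- **Step 4.** Elimination to the styrene or partial retention through aryl participation may erode the inversion. The fallback inverts the carbinol by oxidation and substrate-controlled reduction instead of SN2 displacement. It sets out from 7. Dess–Martin periodinane (CH2Cl2, 0 °C) gives (3S)-3-(3,5-dimethoxy-2-methylphenyl)butan-2-one F6. LiBH(s-Bu)3 (THF, −78 °C) adds hydride in the Felkin–Anh sense (aryl anti to the incoming hydride) to give (2R,3S)-3-(3,5-dimethoxy-2-methylphenyl)butan-2-ol F7. BBr3 under the conditions of step 5 then gives 10, where the fallback comes back to the route, bypassing 9.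

**Further compounds**

F1 | step 7 | decarboxydihydrocitrinin, (3R,4S)-3,4,5-trimethyl-3,4-dihydro-1H-isochromene-6,8-diol | Oc1cc(O)c(C)c2c1CO[C@H](C)[C@H]2C
F2 | step 7 | (3R,4S)-7-[(dimethylamino)methyl]-3,4,5-trimethyl-3,4-dihydro-1H-isochromene-6,8-diol | CN(C)Cc1c(O)c(C)c2c(c1O)CO[C@H](C)[C@H]2C
F3 | step 7 | (3R,4S)-8-hydroxy-3,4,5-trimethyl-7-methylidene-3,4-dihydro-1H-isochromen-6(7H)-one (ortho-quinone methide, not isolated) | C=C1C(=O)C(C)=C2C(=C1O)CO[C@H](C)[C@H]2C
F4 | step 6 | 2,6-dihydroxy-4-[(2S,3R)-3-hydroxybutan-2-yl]-3-methylbenzoic acid | C[C@@H](O)[C@@H](C)c1cc(O)c(C(=O)O)c(O)c1C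
F5 | step 6 | citrinin, (3R,4S)-6-hydroxy-3,4,5-trimethyl-8-oxo-3,4-dihydroisochromene-7-carboxylic acid | CC1=C2C(=CO[C@H](C)[C@H]2C)C(=O)C(C(=O)O)=C1O
F6 | step 4 | (3S)-3-(3,5-dimethoxy-2-methylphenyl)butan-2-one | CC(=O)[C@@H](C)c1cc(OC)cc(OC)c1C
F7 | step 4 | (2R,3S)-3-(3,5-dimethoxy-2-methylphenyl)butan-2-ol | C[C@@H](O)[C@@H](C)c1cc(OC)cc(OC)c1C
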